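**Retrosynthetic overview** (chroman numbering: O1, C2, C3, C4, C4a, C5–C8, C8a)
1. The target is reached last by freeing the C7/C8 catechol from a diphenylmethylene ketal.
2. The dihydropyran ring is opened at its aryl–CH2 bond C4–C4a and at O1–C2, giving a 2-bromophenol and (2E,6E,10E)-geranylgeranyl methyl carbonate. In the forward direction one flask does both: asymmetric allylic O-alkylation (O1–C2, sets C2), then hydroboration and ring-closing B-alkyl Suzuki–Miyaura coupling (C4–C4a).
3. Enabling feature: C2 (fully substituted, O-bearing) with its methyl group, ring carbons C3 and C4 and the C16 chain is one intact geranylgeranyl unit. Bound to O1 through its tertiary carbon, C3=C4 is a vinyl group, the only monosubstituted alkene among four, and its end carbon C4 faces C4a, the arene carbon ortho to O1. Boron therefore goes to C4 and bromine to C4a without competition.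
4. The bromophenol comes from symmetric 5-methylpyrogallol: a ketal across two neighbouring hydroxyls leaves one outer hydroxyl free, and bromination ortho to it marks C4a. The carbonate comes from geranylgeraniol.
5. Ring order: benzene ring bought; temporary dioxole ring (step 1); dihydropyran ring (step 4); dioxole opened (step 5).

Key step: step 4

Assumption: the (S,S)-diphosphine of step 4 is taken to deliver the (S)-ether from the (2E)-carbonate; if the sense proves opposite, the (R,R)-ligand is used and nothing else changes.

Step 1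
Reactants: 1 5-methylpyrogallol (5-methylbenzene-1,2,3-triol); 2 dichlorodiphenylmethane
Product: 3 6-methyl-2,2-diphenyl-1,3-benzodioxol-4-ol
Conditions: Ph2CCl2 (1.1 equiv), neat, 170 °C, N2 stream
Reagents that add atoms: dichlorodiphenylmethane (2), ClC(Cl)(c1ccccc1)c1ccccc1
Why: Ketal formation from a catechol unit and a gem-dichloride (double O-alkylation) can only bridge two neighbouring hydroxyls in a five-membered dioxole, and because the triol is symmetric either neighbouring pair gives the same product with one outer hydroxyl left free.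

Step 2
Reactants: 3 6-methyl-2,2-diphenyl-1,3-benzodioxol-4-ol; 4 N-bromosuccinimide
Product: 5 5-bromo-6-methyl-2,2-diphenyl-1,3-benzodioxol-4-ol
Conditions: NBS (1.0 equiv), i-Pr2NH (10 mol%), CH2Cl2, 0 °C
Reagents that add atoms: N-bromosuccinimide (4), O=C1CCC(=O)N1Br
Why: Amine-mediated electrophilic bromination of a phenol should deliver bromine from a hydrogen-bonded N-bromoamine to the position ortho to the hydroxyl, here the only free ortho carbon, and it is run before any alkene is in the molecule.

Step 3
Reactants: 6 (2E,6E,10E)-geranylgeraniol; 7 methyl chloroformate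
Product: 8 (2E,6E,10E)-geranylgeranyl methyl carbonate
Conditions: ClCO2Me (1.5 equiv), pyridine (2 equiv), CH2Cl2, 0 °C
Reagents that add atoms: methyl chloroformate (7), COC(=O)Cl
Why: Acylation of a primary allylic alcohol with a chloroformate under pyridine should give the carbonate without touching the alkenes or the (2E) geometry.

Step 4
Reactants: 5 5-bromo-6-methyl-2,2-diphenyl-1,3-benzodioxol-4-ol; 8 (2E,6E,10E)-geranylgeranyl methyl carbonate (1.05 equiv); 9 9-borabicyclo[3.3.1]nonane (9-BBN)
Product: 12 (2S)-2,5-dimethyl-7,8-(diphenylmethylenedioxy)-2-[(3E,7E)-4,8,12-trimethyltrideca-3,7,11-trien-1-yl]chroman, via branched aryl allyl ether 10 (not isolated), via B-alkyl-9-BBN adduct 11 (not isolated)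
Conditions: Pd2(dba)3·CHCl3 (2.5 mol%), (1S,2S)-N,N'-bis[2-(diphenylphosphino)benzoyl]cyclohexane-1,2-diamine (7.5 mol%), CH2Cl2, rt; volatiles removed in vacuo; 9-BBN (1.4 equiv), THF, 0 °C → rt; then degassed aq. K3PO4 (3 equiv), Pd(OAc)2 (5 mol%), SPhos (10 mol%), THF/H2O, 0.02 M, 65 °C
Reagents that add atoms: (2E,6E,10E)-geranylgeranyl methyl carbonate (8), CC(C)=CCC/C(C)=C/CC/C(C)=C/CC/C(C)=C/COC(=O)OC
Why: Zerovalent palladium ionises 8 (loss of CO2; the methoxide formed deprotonates 5) to a 1,1-disubstituted π-allyl complex of divalent palladium, the phenoxide attacks its more substituted end inside the chiral pocket of the diphosphine to give branched ether 10, 9-BBN then puts boron on the end carbon of the vinyl group just created (11), and a second palladium catalyst inserts into the C–Br bond, accepts the primary alkyl group from the base-activated borane and forms the aryl–CH2 bond by reductive elimination. The closest known reaction types are Tsuji–Trost-type asymmetric O-allylation of phenols with 3,3-disubstituted allyl carbonates, 9-BBN hydroboration of a terminal alkene beside trisubstituted ones, and ring-closing B-alkyl Suzuki–Miyaura coupling, run here in one flask as a formal anti-Markovnikov hydroarylation. The dihydropyran ring is closed at its aryl–CH2 bond by C(sp3)–C(sp2) reductive elimination from a seven-membered palladacycle, so that neither a cation nor a radical is generated next to the triene. The one new stereocentre, C2, is controlled by the ligand: the (2E) geometry of 8 fixes which substituent of the allyl terminus is syn and which anti, and the twofold-symmetric diphosphine selects the face to which oxygen is delivered; once the vinyl group is hydroborated C2 is no longer allylic and cannot be ionised again. The step needs branched over linear attack (usual for this ligand class with 3,3-disubstituted allyl units), hydroboration of one alkene out of four (secured by the single monosubstituted C=C against three trisubstituted ones and by the bulk of 9-BBN) and coupling at one ring carbon only (secured by the bromine placed ortho to the phenol oxygen in step 2, with six-membered ring size and dilution favouring closure over oligomerisation).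

Step 5
Reactants: 12 (2S)-2,5-dimethyl-7,8-(diphenylmethylenedioxy)-2-[(3E,7E)-4,8,12-trimethyltrideca-3,7,11-trien-1-yl]chroman
Product: 13 (2S)-2,5-dimethyl-2-[(3E,7E)-4,8,12-trimethyltrideca-3,7,11-trien-1-yl]-3,4-dihydro-2H-chromene-7,8-diol (target)
Conditions: AcOH/H2O (4:1), degassed, 80 °C, Ar
Reagents that add atoms: none
Why: Acid hydrolysis of the diphenylmethylene ketal should proceed through a diaryl-stabilised oxocarbenium ion and release benzophenone, while acetic acid is too weak to protonate the trisubstituted alkenes or to ionise the tertiary aryl ether, so C2 and the (E) alkenes stay untouched.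

**Compound list**
1 | 5-methylpyrogallol (5-methylbenzene-1,2,3-triol) | Cc1cc(O)c(O)c(O)c1 | starting material
2 | dichlorodiphenylmethane | ClC(Cl)(c1ccccc1)c1ccccc1 | starting material
3 | 6-methyl-2,2-diphenyl-1,3-benzodioxol-4-ol | Cc1cc(O)c2OC(c3ccccc3)(c3ccccc3)Oc2c1 | intermediate
4 | N-bromosuccinimide | O=C1CCC(=O)N1Br | starting material
5 | 5-bromo-6-methyl-2,2-diphenyl-1,3-benzodioxol-4-ol | Cc1cc2OC(c3ccccc3)(c3ccccc3)Oc2c(O)c1Br | intermediate
6 | (2E,6E,10E)-geranylgeraniol, (2E,6E,10E)-3,7,11,15-tetramethylhexadeca-2,6,10,14-tetraen-1-ol | CC(C)=CCC/C(C)=C/CC/C(C)=C/CC/C(C)=C/CO | starting material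
7 | methyl chloroformate | COC(=O)Cl | starting material
8 | (2E,6E,10E)-geranylgeranyl methyl carbonate | CC(C)=CCC/C(C)=C/CC/C(C)=C/CC/C(C)=C/COC(=O)OC | intermediate
9 | 9-borabicyclo[3.3.1]nonane (9-BBN, used as its dimer) | B1C2CCCC1CCC2 | starting material
10 | 5-bromo-6-methyl-2,2-diphenyl-4-{[(3S,6E,10E)-3,7,11,15-tetramethylhexadeca-1,6,10,14-tetraen-3-yl]oxy}-1,3-benzodioxole | CC(C)=CCC/C(C)=C/CC/C(C)=C/CC[C@@](C)(C=C)Oc1c(Br)c(C)cc2OC(c3ccccc3)(c3ccccc3)Oc12 | intermediate (not isolated)
11 | 9-[(3R,6E,10E)-3-(5-bromo-6-methyl-2,2-diphenyl-1,3-benzodioxol-4-yloxy)-3,7,11,15-tetramethylhexadeca-6,10,14-trien-1-yl]-9-borabicyclo[3.3.1]nonane (same spatial arrangement as 10; the descriptor changes by priority only) | CC(C)=CCC/C(C)=C/CC/C(C)=C/CC[C@@](C)(CCB1C2CCCC1CCC2)Oc1c(Br)c(C)cc2OC(c3ccccc3)(c3ccccc3)Oc12 | intermediate (not isolated)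
12 | (2S)-2,5-dimethyl-7,8-(diphenylmethylenedioxy)-2-[(3E,7E)-4,8,12-trimethyltrideca-3,7,11-trien-1-yl]chroman | CC(C)=CCC/C(C)=C/CC/C(C)=C/CC[C@@]1(C)CCc2c(C)cc3OC(c4ccccc4)(c4ccccc4)Oc3c2O1 | intermediate
13 | (2S)-2,5-dimethyl-2-[(3E,7E)-4,8,12-trimethyltrideca-3,7,11-trien-1-yl]-3,4-dihydro-2H-chromene-7,8-diol | CC(C)=CCC/C(C)=C/CC/C(C)=C/CC[C@@]1(C)CCc2c(C)cc(O)c(O)c2O1 | target

**Step count**
Total: 5 steps. Longest linear sequence: 4 steps (1, 2, 4, 5); step 3 is a one-step branch.

**Steps most likely to fail**

Step 4. The crowded phenoxide, substituted on both ortho positions, may attack the unhindered allyl terminus (linear ether) or add with poor facial selectivity. In the last stage, oxidative addition at the hindered, electron-rich C–Br bond may be slow. The fallback drops the bromine and closes the same bond by electrophilic substitution at the C–H position. It sets out from 3 and 8 and comes back at 12. The same palladium/diphosphine system should convert 3, which has only one tied-back ortho substituent, into 6-methyl-2,2-diphenyl-4-{[(3S,6E,10E)-3,7,11,15-tetramethylhexadeca-1,6,10,14-tetraen-3-yl]oxy}-1,3-benzodioxole F1, which is isolated. 9-BBN in THF should give the B-alkyl-9-BBN adduct F2, and NaOH/H2O2 the primary alcohol (3S,6E,10E)-3-(6-methyl-2,2-diphenyl-1,3-benzodioxol-4-yloxy)-3,7,11,15-tetramethylhexadeca-6,10,14-trien-1-ol F3. Tf2O with 2,6-di-tert-butyl-4-methylpyridine in CH2Cl2 (−78 → 0 °C) should form the primary triflate F4. This should close by intramolecular Friedel–Crafts alkylation onto the only ring carbon within reach (ortho to the ether oxygen, para to a ketal oxygen) to give 12.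

Step 2. Bromination para to the hydroxyl, or twofold bromination, may compete. The fallback uses directed ortho-metalation, and sets out from 3 and comes back at 5. Diethylcarbamoyl chloride with K2CO3 in MeCN should give 6-methyl-2,2-diphenyl-1,3-benzodioxol-4-yl N,N-diethylcarbamate F5. s-BuLi/TMEDA in THF at −78 °C should lithiate the only position ortho to the carbamate, giving the 5-lithio carbamate F6. Quenching with 1,2-dibromotetrachloroethane should give 5-bromo-6-methyl-2,2-diphenyl-1,3-benzodioxol-4-yl N,N-diethylcarbamate F7, and KOH in EtOH/H2O at reflux should free 5.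

Step 5. Acid may hydrate or cyclise the chain alkenes, and the freed catechol may be oxidised by air. The fallback sets out from 12 and comes back at 13. Dissolving-metal cleavage (Li, NH3(l)/THF, −78 °C, then NH4Cl) should break the two benzhydryl-type C–O bonds by electron transfer and release the ketal carbon as diphenylmethane. Isolated trisubstituted alkenes and the alkyl aryl ether of the chroman are inert to these conditions, and no acid is involved. No new isolable compound arises (entry F0).

Further compounds
F1 | step 4 | 6-methyl-2,2-diphenyl-4-{[(3S,6E,10E)-3,7,11,15-tetramethylhexadeca-1,6,10,14-tetraen-3-yl]oxy}-1,3-benzodioxole | CC(C)=CCC/C(C)=C/CC/C(C)=C/CC[C@@](C)(C=C)Oc1cc(C)cc2OC(c3ccccc3)(c3ccccc3)Oc12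
F2 | step 4 | 9-[(3R,6E,10E)-3-(6-methyl-2,2-diphenyl-1,3-benzodioxol-4-yloxy)-3,7,11,15-tetramethylhexadeca-6,10,14-trien-1-yl]-9-borabicyclo[3.3.1]nonane | CC(C)=CCC/C(C)=C/CC/C(C)=C/CC[C@@](C)(CCB1C2CCCC1CCC2)Oc1cc(C)cc2OC(c3ccccc3)(c3ccccc3)Oc12
F3 | step 4 | (3S,6E,10E)-3-(6-methyl-2,2-diphenyl-1,3-benzodioxol-4-yloxy)-3,7,11,15-tetramethylhexadeca-6,10,14-trien-1-ol | CC(C)=CCC/C(C)=C/CC/C(C)=C/CC[C@@](C)(CCO)Oc1cc(C)cc2OC(c3ccccc3)(c3ccccc3)Oc12
F4 | step 4 | (3S,6E,10E)-3-(6-methyl-2,2-diphenyl-1,3-benzodioxol-4-yloxy)-3,7,11,15-tetramethylhexadeca-6,10,14-trien-1-yl trifluoromethanesulfonate | CC(C)=CCC/C(C)=C/CC/C(C)=C/CC[C@@](C)(CCOS(=O)(=O)C(F)(F)F)Oc1cc(C)cc2OC(c3ccccc3)(c3ccccc3)Oc12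
F5 | step 2 | 6-methyl-2,2-diphenyl-1,3-benzodioxol-4-yl N,N-diethylcarbamate | CCN(CC)C(=O)Oc1cc(C)cc2OC(c3ccccc3)(c3ccccc3)Oc12
F6 | step 2 | 5-lithio-6-methyl-2,2-diphenyl-1,3-benzodioxol-4-yl N,N-diethylcarbamate | CCN(CC)C(=O)Oc1c([Li])c(C)cc2OC(c3ccccc3)(c3ccccc3)Oc12
F7 | step 2 | 5-bromo-6-methyl-2,2-diphenyl-1,3-benzodioxol-4-yl N,N-diethylcarbamate | CCN(CC)C(=O)Oc1c(Br)c(C)cc2OC(c3ccccc3)(c3ccccc3)Oc12
F0 | step 5 | none | none
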